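We read the west flask at 93 s, so we first ask how many lifetimes of Sub fit into that time.

| setting | east | south-east | north | west |
|---|---|---|---|---|
| Sub | 0.0800 M | 0.0400 M | 0.0800 M | 0.0260 M |
| Rgt | 0.120 M | 0.0800 M | 0.240 M | 0.240 M |
| time |  |  |  | 93 s |

| run | time / s | [Prd] / M |
|---|---|---|
| east run | 3.7 | 0.00247 |
| east run | 6.4 | 0.00438 |
| east run | 11 | 0.00768 |
| east run | 19 | 0.01131 |
| east run | 32 | 0.01717 |
| east run | 54 | 0.02292 |
| east run | 93 | 0.02751 |
| south-east run | 3.7 | 0.00118 |
| south-east run | 6.4 | 0.00104 |
| south-east run | 11 | 0.00246 |
| south-east run | 19 | 0.00409 |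
| south-east run | 32 | 0.00551 |
| south-east run | 54 | 0.00870 |
| south-east run | 93 | 0.01154 |
| north run | 3.7 | 0.00581 |
| north run | 6.4 | 0.00981 |
| north run | 11 | 0.01529 |
| north run | 19 | 0.02288 |
| north run | 32 | 0.03080 |
| north run | 54 | 0.03666 |
| north run | 93 | 0.03622 |

(each reading ± 2 × 10⁻⁴ M)

- Overall: Sub + Rgt -> Prd.
- Constant volume, constant temperature.
- "The second partner" is Rgt.
- An order is taken over about fifteen percent of the charge, up and down.

- apparent order in [Sub] of the starting rate, round the charge of the east run (the rate where two percent of its Sub have turned into Prd) (one fixed amount of Prd, the same in the runs compared)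
- apparent order in [Rgt] of the starting rate, round the charge of the east run (the rate where two percent of its Sub have turned into Prd)
- Prd in the west run at 93 s, as a share of the Sub charged

Does a lifetime depend on Rgt? The north run carries twice the Rgt of the east run at the same Sub, and its first reading is 2.35 times the east one. Our reading of the Rgt order is therefore 1.23.

Does it depend on the Sub charge? East over south-east at 11 s reads 3.12. After removing the Rgt factor, our reading of the Sub order is 0.921, close to one. The fraction of Sub turned per second thus follows Rgt, and the west run can borrow it from the north run, which has the same Rgt charge.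

The north run's first reading, as a fraction of its Sub per second, multiplied by 93 s, gives 1.83. This is the turnover count: the initial fractional rate times the time of reading.

In the west run Rgt stands at 9.23 times Sub, so Sub decays in a pseudo-first-order way, and the count gives 83.9% of it turned.

How much of that remains as Prd? The north run reads 0.03666 M at 54 s and 0.03622 M at 93 s, flat within the scatter, at 45.3% of its charge. That share is our figure for the west run.

The forecast gives orders of 1 (0.8 to 1.2) in Sub and 1.15 (0.95 to 1.35) in Rgt. For the west run it gives 47% (41% to 56%), reasoning that “its fractional yield should resemble north's”.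

The flask gives orders of 1.0 in Sub and 1.2 in Rgt, and 46.0% of the Sub charged as Prd in the west run at 93 s.

    Sub + Rgt → Prd (0.06710 M⁻¹ s⁻¹)
    Sub + 2 Rgt → Prd + Rgt (0.1000 M⁻² s⁻¹)
    Prd + Rgt → Sid (0.02880 M⁻¹ s⁻¹)
    Prd → Q (0.004140 s⁻¹)

That west value is 38 percentage points below the share of Sub that a count of 1.83 says has turned. The west run without the turning of Prd and Rgt into Sid reaches 66.1%, a gain of 20 points. Even that run stays below the count's share, by 18 points.

Readings and results were generated by integration on assumed constants; noise was put on by code.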